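**Retrosynthetic overview**
1. Target 11 ⇐ (2S)-5-prenyloxyflavanone 8: the prenyl group is moved from O5 to C8 by a para-Claisen (Claisen–Cope) rearrangement as the last step.
2. 8 ⇐ chalcone 6: the O1–C2 bond is made by a catalytic enantioselective 6-endo oxa-Michael ring closure, which forms ring C and sets C2.
3. 6 ⇐ ketone 3 + 4-methoxybenzaldehyde 4 (Claisen–Schmidt condensation).
4. 3 ⇐ 2',6'-dihydroxy-4'-methoxyacetophenone 1 + prenyl bromide 2; the mono-O-prenyl ether leaves a single free phenol, so only one flavanone regioisomer can form, and it carries the prenyl unit for the last step.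
5. Ring order: rings A and B are bought; ring C is closed in step 3.

Assumption: 1 and the cinchona squaramide of step 3 are bought as catalogue compounds; the sense of induction in step 3 is to be confirmed by CD and chiral HPLC, and the route is written for the pseudoenantiomer that delivers 2S.

**Step 1**
Reactants: 1 2',6'-dihydroxy-4'-methoxyacetophenone; 2 prenyl bromide (1-bromo-3-methylbut-2-ene)
Product: 3 1-[2-hydroxy-4-methoxy-6-(3-methylbut-2-enyloxy)phenyl]ethanone
Conditions: 2 (1.05 equiv), K2CO3 (1.5 equiv), acetone, reflux, 6 h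
Reagents that add atoms: prenyl bromide (compound 2), CC(C)=CCBr
Why: Williamson O-alkylation (SN2) of one of two equivalent phenols; K2CO3 in acetone favours O- over C-prenylation, and the remaining OH is locked in a hydrogen bond to the ketone, so the second alkylation is much slower; no stereocentre is formed.

**Step 2**
Reactants: 3 1-[2-hydroxy-4-methoxy-6-(3-methylbut-2-enyloxy)phenyl]ethanone; 4 4-methoxybenzaldehyde
Product: 6 (E)-1-[2-hydroxy-4-methoxy-6-(3-methylbut-2-enyloxy)phenyl]-3-(4-methoxyphenyl)prop-2-en-1-one, via aldol adduct 5 (not isolated)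
Conditions: 4 (1.2 equiv), KOH (50% aq., 10 equiv), EtOH, 0 °C → rt, 24 h; then cold 1 M HCl to pH 4; crystallise from EtOH
Reagents that add atoms: 4-methoxybenzaldehyde (compound 4), COc1ccc(C=O)cc1
Why: Claisen–Schmidt (crossed aldol) condensation with a non-enolisable aldehyde, followed by E1cB dehydration of 5 to the E-enone; this is the standard entry to 2'-hydroxy-4',6'-dialkoxychalcones, the product rests as the chalcone phenolate in strong base (so it does not ring-close), and the prenyl ether is base-stable.

**Step 3**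
Reactants: 6 (E)-1-[2-hydroxy-4-methoxy-6-(3-methylbut-2-enyloxy)phenyl]-3-(4-methoxyphenyl)prop-2-en-1-one
Product: 8 (2S)-7-methoxy-2-(4-methoxyphenyl)-5-(3-methylbut-2-enyloxy)chroman-4-one, via enol tautomer 7 (not isolated)
Conditions: 3-{[3,5-bis(trifluoromethyl)phenyl]amino}-4-[(6'-methoxycinchonan-9-yl)amino]cyclobut-3-ene-1,2-dione (9-epi squaramide, 10 mol%; quinine or quinidine series, whichever gives the 2S product), PhMe/CH2Cl2 4:1, 0 °C, 48–72 h
Reagents that add atoms: none
Why: Proposed new method: catalytic enantioselective 6-endo-trig intramolecular oxa-Michael addition of an unactivated 2'-hydroxychalcone (no α-ester); the quinuclidine nitrogen deprotonates the 2'-OH, breaking its hydrogen bond to the ketone, and holds the phenoxide as a tight ion pair, while the squaramide N–H pair binds the enone oxygen in the s-cis conformer, so with the catalyst of the appropriate handedness the phenoxide adds to the Si face of C-β (which gives 2S) and the ammonium protonates enolate 7 at C3; the 6'-prenyloxy group twists the aryl ketone out of conjugation, which makes the enone more reactive and the ring closure strongly downhill, so retro-oxa-Michael racemisation should be negligible at 0 °C; closest known reaction type: cinchona thiourea or squaramide-catalysed oxa-Michael cyclisation of α-alkoxycarbonyl-activated 2'-hydroxychalcones to flavanones, and the moderately selective cinchona-alkaloid cyclisation of simple 2'-hydroxychalcones.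

**Step 4**
Reactants: 8 (2S)-7-methoxy-2-(4-methoxyphenyl)-5-(3-methylbut-2-enyloxy)chroman-4-one
Product: 11 flowerine [(2S)-5-hydroxy-7-methoxy-2-(4-methoxyphenyl)-8-(3-methylbut-2-enyl)chroman-4-one], via ortho-dienone 9 (not isolated), via para-dienone 10 (not isolated)
Conditions: Eu(fod)3 [tris(6,6,7,7,8,8,8-heptafluoro-2,2-dimethyloctane-3,5-dionato)europium] (10 mol%), dry CHCl3, 65 °C, sealed tube, 24 h
Reagents that add atoms: none
Why: Lewis-acid-catalysed aromatic para-Claisen (Claisen–Cope) rearrangement, known for 5-prenyloxyflavanones: trivalent europium bound at the C4 carbonyl and O5 accelerates the [3,3] shift to C6 (9, reverse prenyl), a Cope [3,3] shift carries the group to C8 with a second allylic inversion (10, normal prenyl), and enolisation gives the chelated 5-OH phenol; no bond to C2 is broken, so the 2S centre is kept.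

**Compound list**
1 | 2',6'-dihydroxy-4'-methoxyacetophenone | CC(=O)c1c(O)cc(OC)cc1O | starting material
2 | prenyl bromide (1-bromo-3-methylbut-2-ene) | CC(C)=CCBr | starting material
3 | 1-[2-hydroxy-4-methoxy-6-(3-methylbut-2-enyloxy)phenyl]ethanone | CC(=O)c1c(O)cc(OC)cc1OCC=C(C)C | intermediate
4 | 4-methoxybenzaldehyde | COc1ccc(C=O)cc1 | starting material
5 | 3-hydroxy-1-[2-hydroxy-4-methoxy-6-(3-methylbut-2-enyloxy)phenyl]-3-(4-methoxyphenyl)propan-1-one (racemic aldol adduct) | COc1ccc(C(O)CC(=O)c2c(O)cc(OC)cc2OCC=C(C)C)cc1 | intermediate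
6 | (E)-1-[2-hydroxy-4-methoxy-6-(3-methylbut-2-enyloxy)phenyl]-3-(4-methoxyphenyl)prop-2-en-1-one | COc1ccc(/C=C/C(=O)c2c(O)cc(OC)cc2OCC=C(C)C)cc1 | intermediate
7 | (2S)-7-methoxy-2-(4-methoxyphenyl)-5-(3-methylbut-2-enyloxy)-2H-chromen-4-ol (enol of 8, present as its enolate ion-paired to the protonated catalyst) | COc1ccc([C@@H]2C=C(O)c3c(OCC=C(C)C)cc(OC)cc3O2)cc1 | intermediate
8 | (2S)-7-methoxy-2-(4-methoxyphenyl)-5-(3-methylbut-2-enyloxy)chroman-4-one | COc1ccc([C@@H]2CC(=O)c3c(OCC=C(C)C)cc(OC)cc3O2)cc1 | intermediate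
9 | (2S)-7-methoxy-2-(4-methoxyphenyl)-6-(2-methylbut-3-en-2-yl)-2,3-dihydrochromene-4,5(6H)-dione (ortho-dienone, both C6 epimers) | COc1ccc([C@@H]2CC(=O)C3=C(O2)C=C(OC)C(C(C)(C)C=C)C3=O)cc1 | intermediate
10 | (2S)-7-methoxy-2-(4-methoxyphenyl)-8-(3-methylbut-2-enyl)-2,3-dihydrochromene-4,5(8H)-dione (para-dienone, both C8 epimers) | COc1ccc([C@@H]2CC(=O)C3=C(O2)C(CC=C(C)C)C(OC)=CC3=O)cc1 | intermediate
11 | flowerine, (2S)-5-hydroxy-7-methoxy-2-(4-methoxyphenyl)-8-(3-methylbut-2-enyl)chroman-4-one | COc1ccc([C@@H]2CC(=O)c3c(O)cc(OC)c(CC=C(C)C)c3O2)cc1 | target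

**Totals**
Total step count: 4. Longest linear sequence: 4 steps (1 → 3 → 6 → 8 → 11).

**Steps most likely to fail, with fallbacks**

Step 3 (proposed new method) is the main risk: the enantioselectivity may be low or turnover may be slow. The fallback uses known chemistry and sets out from chalcone 6. Heating 6 with NaOAc in EtOH at reflux gives racemic 7-methoxy-2-(4-methoxyphenyl)-5-(3-methylbut-2-enyloxy)chroman-4-one F1. Kinetic resolution of F1 by asymmetric transfer hydrogenation (RuCl(p-cymene)[(R,R)-TsDPEN] 1 mol%, HCO2H/Et3N 5:2, EtOAc, rt, to about 55% conversion) reduces the 2R enantiomer to the cis-flavanol (2R,4R)-7-methoxy-2-(4-methoxyphenyl)-5-(3-methylbut-2-enyloxy)chroman-4-ol F2. The unreacted ketone is the 2S enantiomer, which is separated by chromatography and is compound 8, where the fallback comes back to the route. The fast-reacting enantiomer is assigned from the usual aryl-ketone facial rule and the cis preference of flavanone reduction, and should be checked on the first run.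

Step 4 is the second risk: ortho-Claisen product (the 6-(2-methylbut-3-en-2-yl) isomer, from enolisation of 9 before the Cope shift) may compete, and the Lewis acid at 65 °C could erode the ee by ring opening. The fallback moves the rearrangement to a stage with no stereocentre and sets out from ketone 3. Heating 3 in N,N-diethylaniline at 200 °C (thermal para-Claisen–Cope) gives 1-[2,6-dihydroxy-4-methoxy-3-(3-methylbut-2-enyl)phenyl]ethanone F3. Protection of the less hindered 6-OH (MOMCl 1.05 equiv, iPr2NEt, CH2Cl2, 0 °C) gives 1-[2-hydroxy-4-methoxy-6-(methoxymethoxy)-3-(3-methylbut-2-enyl)phenyl]ethanone F4. Claisen–Schmidt condensation of F4 with 4 (KOH, EtOH, rt) gives (E)-1-[2-hydroxy-4-methoxy-6-(methoxymethoxy)-3-(3-methylbut-2-enyl)phenyl]-3-(4-methoxyphenyl)prop-2-en-1-one F5. Ring closure under the step 3 conditions, through the only free phenol, gives (2S)-7-methoxy-5-(methoxymethoxy)-2-(4-methoxyphenyl)-8-(3-methylbut-2-enyl)chroman-4-one F6. Removal of the MOM group (1 M HCl, MeOH, 40 °C) gives 11, where the fallback comes back to the route.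

Step 1 is the third risk: C-prenylation of the electron-rich ring or bis-alkylation may lower the yield of the mono-ether. The fallback sets out from 1 and replaces phenoxide alkylation by a Mitsunobu etherification with 3-methylbut-2-en-1-ol (PPh3, DIAD, THF, 0 °C → rt, 1.0 equiv of alcohol). This reacts at oxygen only, under neutral conditions, and gives 3 directly, where the fallback comes back to the route; it makes no new compound (F0).

**Further compounds**
F1 | step 3 | racemic 7-methoxy-2-(4-methoxyphenyl)-5-(3-methylbut-2-enyloxy)chroman-4-one | COc1ccc(C2CC(=O)c3c(OCC=C(C)C)cc(OC)cc3O2)cc1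
F2 | step 3 | (2R,4R)-7-methoxy-2-(4-methoxyphenyl)-5-(3-methylbut-2-enyloxy)chroman-4-ol | COc1ccc([C@H]2C[C@@H](O)c3c(OCC=C(C)C)cc(OC)cc3O2)cc1
F3 | step 4 | 1-[2,6-dihydroxy-4-methoxy-3-(3-methylbut-2-enyl)phenyl]ethanone | CC(=O)c1c(O)cc(OC)c(CC=C(C)C)c1O
F4 | step 4 | 1-[2-hydroxy-4-methoxy-6-(methoxymethoxy)-3-(3-methylbut-2-enyl)phenyl]ethanone | CC(=O)c1c(OCOC)cc(OC)c(CC=C(C)C)c1O
F5 | step 4 | (E)-1-[2-hydroxy-4-methoxy-6-(methoxymethoxy)-3-(3-methylbut-2-enyl)phenyl]-3-(4-methoxyphenyl)prop-2-en-1-one | COc1ccc(/C=C/C(=O)c2c(OCOC)cc(OC)c(CC=C(C)C)c2O)cc1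
F6 | step 4 | (2S)-7-methoxy-5-(methoxymethoxy)-2-(4-methoxyphenyl)-8-(3-methylbut-2-enyl)chroman-4-one | COc1ccc([C@@H]2CC(=O)c3c(OCOC)cc(OC)c(CC=C(C)C)c3O2)cc1
F0 | step 1 | none | none
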